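**Retrosynthetic overview**

1. Target 23 ⇐ tert-butyl ester 21 ⇐ (Z)-enol triflate 18 + acetoxymethylzinc bromide (C13–C16); 18 ⇐ β-keto ester 17.
2. 17 ⇐ enyne ketone 12 + bromo keto ester 15: radical addition to the vinyl group (C11–C12), then 6-exo-dig radical closure of ring B (C8–C9); this also gives the exocyclic methylene and sets C9.
3. 12 ⇐ enone 9 by anti conjugate addition of a vinyl group (C10 quaternary, trans to the C5 chain).
4. 9 ⇐ cyclopentanone 5 by radical one-carbon ring expansion (silyl enol ether, cyclopropane, FeCl3): ring A is made first as a five-membered ring and enlarged to six.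
5. 5 ⇐ 4,4-dimethylcyclopentenone 1 + butynyl Grignard from 2 (catalytic asymmetric conjugate addition sets C5) + methyl iodide. Ring order: A, then B.

Assumption: labdane numbering (C1–C20) is used for positions in the text; the ligand enantiomer in step 1 is assigned by analogy and is exchanged for its antipode if the first run gives the (3R) adduct.

**Step 1**
Reactants: 1 4,4-dimethylcyclopent-2-en-1-one; 2 (4-bromobut-1-yn-1-yl)trimethylsilane (but-3-ynyl bromide with a trimethylsilyl protecting group on the alkyne)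
Product: 5 (2S,3S)-2,4,4-trimethyl-3-[4-(trimethylsilyl)but-3-yn-1-yl]cyclopentan-1-one, via Grignard reagent 3 (not isolated), via magnesium enolate 4 (not isolated)
Conditions: 2, Mg, Et2O, 35 °C; then 1, CuBr·SMe2 (5 mol %), (R)-1-[(SP)-2-(diphenylphosphino)ferrocenyl]ethyldicyclohexylphosphine (6 mol %), t-BuOMe, −78 °C; then MeI, DMPU, −78 → 0 °C
Reagents that add atoms: iodomethane, CI
Why: Copper-catalysed asymmetric conjugate addition of a Grignard reagent to a cyclic enone sets C5 (3S here) under catalyst control, and C-methylation of the resulting magnesium enolate brings in C20 trans to the new chain (this second centre is erased in step 2).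

**Step 2**
Reactants: 5 (2S,3S)-2,4,4-trimethyl-3-[4-(trimethylsilyl)but-3-yn-1-yl]cyclopentan-1-one
Product: 6 trimethyl({(3R)-2,4,4-trimethyl-3-[4-(trimethylsilyl)but-3-yn-1-yl]cyclopent-1-en-1-yl}oxy)silane
Conditions: Me3SiCl, NaI, Et3N, MeCN, 25 → 40 °C
Reagents that add atoms: chlorotrimethylsilane, C[Si](C)(C)Cl
Why: Thermodynamic silyl enol ether formation (iodotrimethylsilane made in situ, amine base) gives the more substituted, tetrasubstituted enol ether towards the methyl-bearing carbon; C5 is untouched.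

**Step 3**
Reactants: 6 trimethyl({(3R)-2,4,4-trimethyl-3-[4-(trimethylsilyl)but-3-yn-1-yl]cyclopent-1-en-1-yl}oxy)silane
Product: 7 trimethyl({(1S,2R,5S)-1,3,3-trimethyl-2-[4-(trimethylsilyl)but-3-yn-1-yl]bicyclo[3.1.0]hexan-5-yl}oxy)silane
Conditions: Et2Zn, CH2I2, CH2Cl2, 0 → 25 °C
Reagents that add atoms: diiodomethane, ICI
Why: Simmons–Smith cyclopropanation (Furukawa variant) of the electron-rich enol ether adds the future C1 anti to the side chain while the silyl alkyne is inert; both new centres are destroyed in step 4, so the facial ratio is of no consequence.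

**Step 4**
Reactants: 7 trimethyl({(1S,2R,5S)-1,3,3-trimethyl-2-[4-(trimethylsilyl)but-3-yn-1-yl]bicyclo[3.1.0]hexan-5-yl}oxy)silane
Product: 9 (4R)-3,5,5-trimethyl-4-[4-(trimethylsilyl)but-3-yn-1-yl]cyclohex-2-en-1-one, via chloro ketone 8 (not isolated)
Conditions: FeCl3 (2.2 equiv), DMF, 0 °C; then Et3N, CH2Cl2, 25 °C
Reagents that add atoms: none
Why: Ito–Saegusa radical ring expansion: one-electron oxidation by FeCl3 (trivalent iron) cleaves the internal cyclopropane bond to the tertiary β-keto radical at C10 (ring A becomes six-membered with the ketone at C2), chlorine transfer gives 8, and E1cB loss of HCl towards C1 gives the conjugated enone without touching C5.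

**Step 5**
Reactants: 9 (4R)-3,5,5-trimethyl-4-[4-(trimethylsilyl)but-3-yn-1-yl]cyclohex-2-en-1-one; 10 ethenylmagnesium bromide
Product: 12 (3S,4R)-4-(but-3-yn-1-yl)-3-ethenyl-3,5,5-trimethylcyclohexan-1-one, via silyl enol ether 11 (not isolated)
Conditions: 10 (2.5 equiv), CuBr·SMe2 (10 mol %), Me3SiCl, HMPA, THF, −78 → −40 °C; then K2CO3 (0.2 equiv), MeOH, 25 °C
Reagents that add atoms: none
Why: Chlorosilane-accelerated copper-catalysed conjugate addition (Nakamura–Kuwajima conditions, known for isophorone-type enones) delivers the vinyl group anti to the pseudoaxial C5 chain and so sets the quaternary C10 trans to it; methanolysis then cleaves the enol silyl ether and the alkynyl silane in the same flask.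

**Step 6**
Reactants: 13 4-methylideneoxetan-2-one (diketene)
Product: 15 tert-butyl 4-bromo-3-oxobutanoate, via acyl bromide 14 (not isolated)
Conditions: Br2, CH2Cl2, −30 °C; then t-BuOH, pyridine, −30 → 0 °C
Reagents that add atoms: bromine, BrBr; 2-methylpropan-2-ol, CC(C)(C)O
Why: Brominative ring opening of diketene gives 4-bromoacetoacetyl bromide, which is esterified in situ (acyl substitution) to the tert-butyl ester that later protects C15.

**Step 7**
Reactants: 12 (3S,4R)-4-(but-3-yn-1-yl)-3-ethenyl-3,5,5-trimethylcyclohexan-1-one; 15 tert-butyl 4-bromo-3-oxobutanoate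
Product: 17 tert-butyl 5-[(1R,4aR,8aR)-5,5,8a-trimethyl-2-methylidene-7-oxodecahydronaphthalen-1-yl]-3-oxopentanoate, via vinyl bromide 16 (not isolated)
Conditions: 15 (1.5 equiv), fac-Ir(ppy)3 (1 mol %; ppy = 2-phenylpyridinate, C11H8N), MeCN, blue LEDs, 25 °C; then Bu3SnH (2.5 equiv, syringe pump), AIBN, 80 °C
Reagents that add atoms: none
Why: Proposed new method: the excited iridium photocatalyst reduces the C–Br bond of 15 to an electrophilic 2-oxoalkyl radical that adds to the terminal carbon of the vinyl group (faster than to the terminal alkyne) to form C11–C12; the secondary C9 radical then closes ring B by 6-exo-dig attack on the alkyne through a chair transition state with the new chain equatorial (C9 set relative to the fixed C5 and C10, expected about 4:1), and the vinyl radical takes bromine from 15 to carry the chain, so the product stays masked as a vinyl bromide that does not accept a second radical; tributyltin hydride then removes the vinylic bromine (and cyclises any uncyclised secondary bromide through the same C9 radical), so all intermediates converge on the exocyclic methylene; the closest known reaction types are photoredox atom-transfer radical addition of α-bromo carbonyl compounds to alkenes and atom-transfer radical cyclisation of enynes followed by tin hydride reduction.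

**Step 8**
Reactants: 17 tert-butyl 5-[(1R,4aR,8aR)-5,5,8a-trimethyl-2-methylidene-7-oxodecahydronaphthalen-1-yl]-3-oxopentanoate
Product: 18 tert-butyl (2Z)-5-[(1R,4aR,8aR)-5,5,8a-trimethyl-2-methylidene-7-oxodecahydronaphthalen-1-yl]-3-{[(trifluoromethyl)sulfonyl]oxy}pent-2-enoate
Conditions: NaH (1.1 equiv), THF, 0 °C; then PhNTf2, 0 → 25 °C
Reagents that add atoms: N-phenylbis(trifluoromethanesulfonimide), O=S(=O)(N(c1ccccc1)S(=O)(=O)C(F)(F)F)C(F)(F)F
Why: Only the β-keto ester is deprotonated (the ring ketone is far less acidic), and O-sulfonylation of the chelated sodium enolate gives the (Z)-enol triflate with triflate and ester cis, which fixes the side-chain alkene geometry.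

**Step 9**
Reactants: 18 tert-butyl (2Z)-5-[(1R,4aR,8aR)-5,5,8a-trimethyl-2-methylidene-7-oxodecahydronaphthalen-1-yl]-3-{[(trifluoromethyl)sulfonyl]oxy}pent-2-enoate; 19 bromomethyl acetate
Product: 21 tert-butyl (2Z)-4-(acetyloxy)-3-{2-[(1R,4aR,8aR)-5,5,8a-trimethyl-2-methylidene-7-oxodecahydronaphthalen-1-yl]ethyl}but-2-enoate, via organozinc reagent 20 (not isolated)
Conditions: 19, Zn dust, LiCl, THF, 25 °C; then 18, Pd(PPh3)4 (5 mol %), THF, 25 °C
Reagents that add atoms: none
Why: Negishi cross-coupling of an acyloxymethylzinc halide with the enol triflate proceeds with retention of alkene geometry, so the acetoxymethyl group (C16) ends up cis to the ester and the acetate is installed without ever passing through a free hydroxy ester that would lactonise.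

**Step 10**
Reactants: 21 tert-butyl (2Z)-4-(acetyloxy)-3-{2-[(1R,4aR,8aR)-5,5,8a-trimethyl-2-methylidene-7-oxodecahydronaphthalen-1-yl]ethyl}but-2-enoate
Product: 23 (2Z)-4-(acetyloxy)-3-{2-[(1R,4aR,8aR)-5,5,8a-trimethyl-2-methylidene-7-oxodecahydronaphthalen-1-yl]ethyl}but-2-enoic acid, via trimethylsilyl ester 22 (not isolated)
Conditions: Me3SiOSO2CF3, 2,6-lutidine, CH2Cl2, 0 °C; then pH 4 aqueous buffer
Reagents that add atoms: none
Why: Silyl triflate-mediated tert-butyl ester cleavage (loss of isobutene, buffered by lutidine) avoids free strong acid, so the exocyclic alkene does not migrate and the allylic acetate stays; the silyl ester (and any transient silyl enol ether of the ring ketone) is hydrolysed on work-up.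

**Compound list**

1 | 4,4-dimethylcyclopent-2-en-1-one | O=C1C=CC(C)(C)C1 | starting material
2 | (4-bromobut-1-yn-1-yl)trimethylsilane | C[Si](C)(C)C#CCCBr | starting material
3 | [4-(trimethylsilyl)but-3-yn-1-yl]magnesium bromide | C[Si](C)(C)C#CCC[Mg]Br | intermediate
4 | bromomagnesium (3S)-4,4-dimethyl-3-[4-(trimethylsilyl)but-3-yn-1-yl]cyclopent-1-en-1-olate | C[Si](C)(C)C#CCC[C@@H]1C(C)(C)CC(O[Mg]Br)=C1 | intermediate
5 | (2S,3S)-2,4,4-trimethyl-3-[4-(trimethylsilyl)but-3-yn-1-yl]cyclopentan-1-one | C[Si](C)(C)C#CCC[C@@H]1C(C)(C)CC(=O)[C@H]1C | intermediate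
6 | trimethyl({(3R)-2,4,4-trimethyl-3-[4-(trimethylsilyl)but-3-yn-1-yl]cyclopent-1-en-1-yl}oxy)silane | C[Si](C)(C)C#CCC[C@@H]1C(C)(C)CC(O[Si](C)(C)C)=C1C | intermediate
7 | trimethyl({(1S,2R,5S)-1,3,3-trimethyl-2-[4-(trimethylsilyl)but-3-yn-1-yl]bicyclo[3.1.0]hexan-5-yl}oxy)silane | C[Si](C)(C)C#CCC[C@@H]1C(C)(C)C[C@@]2(O[Si](C)(C)C)C[C@@]12C | intermediate
8 | (4R)-3-chloro-3,5,5-trimethyl-4-[4-(trimethylsilyl)but-3-yn-1-yl]cyclohexan-1-one (both C3 epimers) | C[Si](C)(C)C#CCC[C@@H]1C(C)(C)CC(=O)CC1(C)Cl | intermediate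
9 | (4R)-3,5,5-trimethyl-4-[4-(trimethylsilyl)but-3-yn-1-yl]cyclohex-2-en-1-one | C[Si](C)(C)C#CCC[C@@H]1C(C)(C)CC(=O)C=C1C | intermediate
10 | ethenylmagnesium bromide | C=C[Mg]Br | starting material
11 | trimethyl({(3S,4R)-3-ethenyl-3,5,5-trimethyl-4-[4-(trimethylsilyl)but-3-yn-1-yl]cyclohex-1-en-1-yl}oxy)silane | C[Si](C)(C)C#CCC[C@@H]1C(C)(C)CC(O[Si](C)(C)C)=C[C@@]1(C)C=C | intermediate
12 | (3S,4R)-4-(but-3-yn-1-yl)-3-ethenyl-3,5,5-trimethylcyclohexan-1-one | C#CCC[C@@H]1C(C)(C)CC(=O)C[C@@]1(C)C=C | intermediate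
13 | 4-methylideneoxetan-2-one (diketene) | C=C1CC(=O)O1 | starting material
14 | 4-bromo-3-oxobutanoyl bromide | O=C(Br)CC(=O)CBr | intermediate
15 | tert-butyl 4-bromo-3-oxobutanoate | CC(C)(C)OC(=O)CC(=O)CBr | intermediate
16 | tert-butyl 5-[(1S,4aR,8aR)-2-(bromomethylidene)-5,5,8a-trimethyl-7-oxodecahydronaphthalen-1-yl]-3-oxopentanoate (E/Z mixture) | BrC=C1CC[C@@H]2C(C)(C)CC(=O)C[C@@]2(C)[C@@H]1CCC(=O)CC(=O)OC(C)(C)C | intermediate
17 | tert-butyl 5-[(1R,4aR,8aR)-5,5,8a-trimethyl-2-methylidene-7-oxodecahydronaphthalen-1-yl]-3-oxopentanoate | C=C1CC[C@@H]2C(C)(C)CC(=O)C[C@@]2(C)[C@@H]1CCC(=O)CC(=O)OC(C)(C)C | intermediate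
18 | tert-butyl (2Z)-5-[(1R,4aR,8aR)-5,5,8a-trimethyl-2-methylidene-7-oxodecahydronaphthalen-1-yl]-3-{[(trifluoromethyl)sulfonyl]oxy}pent-2-enoate | C=C1CC[C@@H]2C(C)(C)CC(=O)C[C@@]2(C)[C@@H]1CC/C(OS(=O)(=O)C(F)(F)F)=C/C(=O)OC(C)(C)C | intermediate
19 | bromomethyl acetate | CC(=O)OCBr | starting material
20 | (acetyloxymethyl)zinc bromide | CC(=O)OC[Zn]Br | intermediate
21 | tert-butyl (2Z)-4-(acetyloxy)-3-{2-[(1R,4aR,8aR)-5,5,8a-trimethyl-2-methylidene-7-oxodecahydronaphthalen-1-yl]ethyl}but-2-enoate | C=C1CC[C@@H]2C(C)(C)CC(=O)C[C@@]2(C)[C@@H]1CC/C(COC(C)=O)=C/C(=O)OC(C)(C)C | intermediate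
22 | trimethylsilyl (2Z)-4-(acetyloxy)-3-{2-[(1R,4aR,8aR)-5,5,8a-trimethyl-2-methylidene-7-oxodecahydronaphthalen-1-yl]ethyl}but-2-enoate | C=C1CC[C@@H]2C(C)(C)CC(=O)C[C@@]2(C)[C@@H]1CC/C(COC(C)=O)=C/C(=O)O[Si](C)(C)C | intermediate
23 | (2Z)-4-(acetyloxy)-3-{2-[(1R,4aR,8aR)-5,5,8a-trimethyl-2-methylidene-7-oxodecahydronaphthalen-1-yl]ethyl}but-2-enoic acid | C=C1CC[C@@H]2C(C)(C)CC(=O)C[C@@]2(C)[C@@H]1CC/C(=C/C(=O)O)COC(C)=O | target

**Step count and risks**

Total step count: 10. Longest linear sequence: 9 steps (steps 1–5 and 7–10; step 6 is a one-step side branch).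

Most likely to fail, first: step 7. The 2-oxoalkyl radical may add in part to the alkyne, the C9 radical may abstract the propargylic hydrogen at C7 instead of cyclising, and the C9 selectivity may be modest. The fallback sets out from 12 and 15 and returns at 17. Bromide 15 is treated with KSC(=S)OEt in acetone to give the xanthate tert-butyl 4-[(ethoxycarbonothioyl)sulfanyl]-3-oxobutanoate F3. Heating 12 with F3 and dilauroyl peroxide in 1,2-dichloroethane runs the same addition and 6-exo-dig closure under degenerative xanthate transfer, which keeps the C9 radical alive long enough for the slow cyclisation and needs no photocatalyst. This gives the vinyl xanthate tert-butyl 5-[(1S,4aR,8aR)-2-{[(ethoxycarbonothioyl)sulfanyl]methylidene}-5,5,8a-trimethyl-7-oxodecahydronaphthalen-1-yl]-3-oxopentanoate F4, and Bu3SnH with AIBN cleaves its C–S bond to give 17.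

Second: step 5. The β-carbon of 9 is flanked by the C5 chain and the gem-dimethyl group, so the copper reagent may fail to add or add slowly. The fallback sets out from 7 and returns at 12, and forms the C9–C10 bond from the ring-expansion radical instead. Cyclopropane 7 is oxidised with Mn(O2CC5H4N)3 (tris(pyridine-2-carboxylato)manganese, trivalent manganese) in DMF in the presence of (E)-1,2-bis(phenylsulfonyl)ethene. The tertiary C10 radical adds anti to the C5 chain and expels a sulfonyl radical to give the vinyl sulfone (3R,4R)-3,5,5-trimethyl-3-[(E)-2-(phenylsulfonyl)ethenyl]-4-[4-(trimethylsilyl)but-3-yn-1-yl]cyclohexan-1-one F1. Hydrogenolysis of the C–S bond with Na2S2O4 and NaHCO3 in aqueous DMF gives (3S,4R)-3-ethenyl-3,5,5-trimethyl-4-[4-(trimethylsilyl)but-3-yn-1-yl]cyclohexan-1-one F2, and K2CO3 in MeOH removes the alkynyl silane to give 12.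

Third: step 9. The acetoxymethylzinc reagent may decompose, or zerovalent palladium may ionise the allylic acetate of the product. The fallback sets out from 18 and returns at 21. Stille coupling of 18 with tributyl{[(tert-butyldimethylsilyl)oxy]methyl}stannane (Pd(PPh3)4, LiCl, CuI, dioxane, 80 °C) gives the silyl ether tert-butyl (2Z)-4-{[tert-butyl(dimethyl)silyl]oxy}-3-{2-[(1R,4aR,8aR)-5,5,8a-trimethyl-2-methylidene-7-oxodecahydronaphthalen-1-yl]ethyl}but-2-enoate F5. Buffered fluoride (Bu4NF, AcOH, THF, 0 °C) frees the alcohol tert-butyl (2Z)-4-hydroxy-3-{2-[(1R,4aR,8aR)-5,5,8a-trimethyl-2-methylidene-7-oxodecahydronaphthalen-1-yl]ethyl}but-2-enoate F6, whose tert-butyl ester slows lactonisation. F6 is acetylated at once with Ac2O, pyridine and DMAP to give 21.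

**Further compounds**

F1 | step 5 | (3R,4R)-3,5,5-trimethyl-3-[(E)-2-(phenylsulfonyl)ethenyl]-4-[4-(trimethylsilyl)but-3-yn-1-yl]cyclohexan-1-one | C[Si](C)(C)C#CCC[C@@H]1C(C)(C)CC(=O)C[C@@]1(C)/C=C/S(=O)(=O)c1ccccc1
F2 | step 5 | (3S,4R)-3-ethenyl-3,5,5-trimethyl-4-[4-(trimethylsilyl)but-3-yn-1-yl]cyclohexan-1-one | C[Si](C)(C)C#CCC[C@@H]1C(C)(C)CC(=O)C[C@@]1(C)C=C
F3 | step 7 | tert-butyl 4-[(ethoxycarbonothioyl)sulfanyl]-3-oxobutanoate | CCOC(=S)SCC(=O)CC(=O)OC(C)(C)C
F4 | step 7 | tert-butyl 5-[(1S,4aR,8aR)-2-{[(ethoxycarbonothioyl)sulfanyl]methylidene}-5,5,8a-trimethyl-7-oxodecahydronaphthalen-1-yl]-3-oxopentanoate (E/Z mixture) | CCOC(=S)SC=C1CC[C@@H]2C(C)(C)CC(=O)C[C@@]2(C)[C@@H]1CCC(=O)CC(=O)OC(C)(C)C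
F5 | step 9 | tert-butyl (2Z)-4-{[tert-butyl(dimethyl)silyl]oxy}-3-{2-[(1R,4aR,8aR)-5,5,8a-trimethyl-2-methylidene-7-oxodecahydronaphthalen-1-yl]ethyl}but-2-enoate | C=C1CC[C@@H]2C(C)(C)CC(=O)C[C@@]2(C)[C@@H]1CC/C(CO[Si](C)(C)C(C)(C)C)=C/C(=O)OC(C)(C)C
F6 | step 9 | tert-butyl (2Z)-4-hydroxy-3-{2-[(1R,4aR,8aR)-5,5,8a-trimethyl-2-methylidene-7-oxodecahydronaphthalen-1-yl]ethyl}but-2-enoate | C=C1CC[C@@H]2C(C)(C)CC(=O)C[C@@]2(C)[C@@H]1CC/C(CO)=C/C(=O)OC(C)(C)C
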